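## Retrosynthetic overview
1. Open the pyranone C-ring last (O1–C2 bond, cyclodehydration). This gives an o-hydroxyaryl 1,3-diketone, and the 7-O-MOM group comes off in the same acidic step.
2. Disconnect the diketone by a crossed Claisen condensation into a 5-prenylated resacetophenone (A-ring) and methyl 2,2-dimethyl-2H-chromene-6-carboxylate (B-ring).
3. The A-ring fragment comes from C5-selective Friedel–Crafts prenylation of 2,4-dihydroxyacetophenone, followed by selective 4-O-MOM protection.
4. The B-ring fragment comes from methyl 4-hydroxybenzoate by 1,1-dimethylpropargyl ether formation and thermal propargyl Claisen/electrocyclisation.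
5. Ring order: the chromene pyran ring is formed first (on the fragment), and the flavone pyranone ring is formed last.

Assumption: the target (C25H24O4) has no stereocentre and no E/Z-defined alkene, so it is achiral. The "single enantiomer" requirement does not apply and no stereocontrol is needed.

## Route

**Step 1**
Reactants: 1, 2,4-dihydroxyacetophenone; 2, 2-methylbut-3-en-2-ol
Product: 3, 1-[2,4-dihydroxy-5-(3-methylbut-2-enyl)phenyl]ethanone
Conditions: BF3·OEt2 (about 0.6 equiv), dioxane, rt, 2 h; 1 used in slight excess; chromatography (expect about 25–30%; 3-prenyl isomer, chroman by-products and recovered 1 are removed)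
Reagents that add atoms: 2-methylbut-3-en-2-ol, CC(C)(O)C=C (delivers the C5 prenyl unit; its OH leaves as water)
Why: This is a Friedel–Crafts prenylation through the dimethylallyl cation. C5 (ortho to 4-OH, para to 2-OH) is as activated as C3 but much less hindered, so the 5-prenyl isomer is the main C-alkylation product.

**Step 2**
Reactants: 3; 4, chloromethyl methyl ether (MOMCl)
Product: 5, 1-[2-hydroxy-4-(methoxymethoxy)-5-(3-methylbut-2-enyl)phenyl]ethanone
Conditions: MOMCl (1.2 equiv), K2CO3, acetone, 0 °C → rt
Reagents that add atoms: MOMCl, COCCl
Why: This is a chemoselective Williamson-type O-alkylation. The 2-OH is hydrogen-bonded to the ketone and stays unreactive under weak base, so only the 4-OH is protected.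

**Step 3**
Reactants: 6, methyl 4-hydroxybenzoate; 7, 3-chloro-3-methylbut-1-yne
Product: 8, methyl 4-[(2-methylbut-3-yn-2-yl)oxy]benzoate
Conditions: DBU (1.3 equiv), CuCl2·2H2O (cat.), MeCN, 0 °C → rt
Reagents that add atoms: 3-chloro-3-methylbut-1-yne, CC(C)(Cl)C#C
Why: This is a copper-catalysed propargylic etherification. It works well for electron-poor phenols and gives the tertiary aryl propargyl ether without touching the ester.

**Step 4**
Reactants: 8
Product: 9, methyl 2,2-dimethyl-2H-chromene-6-carboxylate
Conditions: PhNEt2, 195–200 °C, 3 h; dilute HCl wash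
Reagents that add atoms: none
Why: This is an aromatic propargyl Claisen rearrangement followed by a [1,5]-H shift and oxa-6π electrocyclisation. The two ortho positions are equivalent, so a single chromene forms with its oxygen para to the ester.

**Step 5**
Reactants: 5; 9
Product: 10, 1-(2,2-dimethyl-2H-chromen-6-yl)-3-[2-hydroxy-4-(methoxymethoxy)-5-(3-methylbut-2-enyl)phenyl]propane-1,3-dione (keto/enol mixture)
Conditions: NaH (4 equiv), THF, reflux, 4–6 h; cold aq. NH4Cl/AcOH quench
Reagents that add atoms: none beyond reactant 9, COC(=O)c1ccc2c(c1)C=CC(C)(C)O2 (aroyl donor; OMe leaves as MeOH)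
Why: This is a crossed Claisen condensation of the phenoxide/enolate dianion with a non-enolisable ester, the direct equivalent of a Baker–Venkataraman diketone. Irreversible deprotonation of the 1,3-diketone drives it, and the MOM, prenyl and chromene groups are inert to base.

**Step 6**
Reactants: 10
Product: 11, Kanzonol E, 2-(2,2-dimethyl-2H-chromen-6-yl)-7-hydroxy-6-(3-methylbut-2-enyl)-4H-chromen-4-one
Conditions: conc. HCl (about 1 M final) in MeOH, 55–60 °C, 1–2 h, TLC-monitored; NaHCO3 work-up
Reagents that add atoms: none (H2O is lost and MOM leaves as CH2(OMe)2)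
Why: This is an acid-catalysed cyclodehydration: the 2-OH adds to the aroyl carbonyl, then water is lost, and the MOM acetal cleaves at the same time. Only the 2-OH can reach the diketone, so only the 6-prenyl-7-hydroxy flavone can form. Short exposure to dilute methanolic HCl is the usual condition under which prenyl and 2,2-dimethylchromene units survive.

## Compound list
1 | 2,4-dihydroxyacetophenone | CC(=O)c1ccc(O)cc1O | starting material
2 | 2-methylbut-3-en-2-ol | CC(C)(O)C=C | starting material
3 | 1-[2,4-dihydroxy-5-(3-methylbut-2-enyl)phenyl]ethanone | CC(=O)c1cc(CC=C(C)C)c(O)cc1O | intermediate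
4 | chloromethyl methyl ether | COCCl | starting material (reagent)
5 | 1-[2-hydroxy-4-(methoxymethoxy)-5-(3-methylbut-2-enyl)phenyl]ethanone | CC(=O)c1cc(CC=C(C)C)c(OCOC)cc1O | intermediate
6 | methyl 4-hydroxybenzoate | COC(=O)c1ccc(O)cc1 | starting material
7 | 3-chloro-3-methylbut-1-yne | CC(C)(Cl)C#C | starting material
8 | methyl 4-[(2-methylbut-3-yn-2-yl)oxy]benzoate | COC(=O)c1ccc(OC(C)(C)C#C)cc1 | intermediate
9 | methyl 2,2-dimethyl-2H-chromene-6-carboxylate | COC(=O)c1ccc2c(c1)C=CC(C)(C)O2 | intermediate
10 | 1-(2,2-dimethyl-2H-chromen-6-yl)-3-[2-hydroxy-4-(methoxymethoxy)-5-(3-methylbut-2-enyl)phenyl]propane-1,3-dione | COCOc1cc(O)c(cc1CC=C(C)C)C(=O)CC(=O)c1ccc2c(c1)C=CC(C)(C)O2 | intermediate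
11 | Kanzonol E (achiral) | CC(C)=CCc1cc2c(=O)cc(-c3ccc4c(c3)C=CC(C)(C)O4)oc2cc1O | target

## Summary
Total steps: 6 (convergent).
Longest linear sequence: 4 steps (1 → 3 → 5 → 10 → 11). The other branch, 6 → 8 → 9 → 10 → 11, is also 4 steps.

Steps most likely to fail, with fallbacks:
1. **Step 1** (low yield, C3/C5 mixture, chroman formation). Fallback: fix the regiochemistry with a halogen instead of relying on electrophilic substitution. Start from 5-bromo- or 5-iodo-2,4-dihydroxyacetophenone, protect the 4-OH as MOM, and install the prenyl group by Pd-catalysed Stille coupling with tributyl(3-methylbut-2-enyl)stannane (or Suzuki coupling with prenyl-Bpin).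
2. **Step 6** (acid may cyclise the o-prenylphenol to a dimethylchroman, or add MeOH to the prenyl or chromene alkene). Fallback: separate the two events and avoid mineral acid. Protect the 7-OH as an allyl ether instead of MOM, cyclodehydrate the diketone in NaOAc-buffered AcOH, then remove the allyl group under neutral conditions with Pd(PPh3)4/morpholine.
3. **Step 5** (the electron-rich p-alkoxybenzoate is a sluggish electrophile). Fallback: switch to the chalcone approach. Make 2,2-dimethyl-2H-chromene-6-carbaldehyde by applying Steps 3–4 to 4-hydroxybenzaldehyde, carry out a Claisen–Schmidt condensation with 5 (KOH, EtOH), and oxidatively cyclise the 2'-hydroxychalcone (cat. I2, DMSO, heat) before removing the MOM group.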